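**Plan**

Numbering: ring A has CO2H at C1, the ether oxygen at C2, OMe at C4 and heptyl at C6; ring B has CO2H at C1′, OH at C2′, the ether oxygen at C4′, OMe at C5′ and heptyl at C6′.
Retrosynthesis: the ring B salicylic acid is masked as an acetonide (benzodioxinone); the diaryl ether is cut at the ring A C2–O bond; ring B is cut at C1′–C6′, then the open chain at C5′–C6′ and C3′–C4′; ring A is cut at its C–I bond and at the benzylic C–C bond of the heptyl group.
Enabling feature: ring B has the pattern of a tetraketide resorcylate (C1′ carboxyl, C2′ and C4′ oxygens, C6′ heptyl), and its one extra oxygen, the C5′ methoxy, sits on the carbon between the two ketones of the unfolded chain, so the whole ring can be carried as a 3-methoxy-2,4-diketone on a dioxinone.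
Forward: the dioxinone is acylated twice (methoxyacetyl, then octanoyl); amine-mediated aldol aromatization closes ring B with only the C4′ hydroxyl free; ring A is made separately by benzylic alkylation and ortho C–H iodination; the rings are joined by copper-catalysed etherification; the acetonide is opened last.
Stereochemistry: the target has no stereocentre; the sp3 centres of the chain and of the aldol intermediate are erased on aromatization.

Key step: step 3

Remark on the chemistry: 7 is racemic and 8 a diastereomer mixture, which is of no consequence since both become arene 9; 1-bromohexane is taken as an additional commercial starting material.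

**Route**

Step 1
Reactants: 1 2,2,6-trimethyl-4H-1,3-dioxin-4-one; 2 methoxyacetyl chloride
Product: 4 6-(3-methoxy-2-oxopropyl)-2,2-dimethyl-4H-1,3-dioxin-4-one, via lithium dioxinone dienolate 3 (not isolated)
Conditions: LiN(SiMe3)2 (2.0 equiv), 1 (2.0 equiv), THF, −78 °C; then 2 (1.0 equiv), −78 °C; aq. NH4Cl
Reagents that add atoms: none
Why: Vinylogous Claisen-type C-acylation, in which the lithium dienolate reacts at its exocyclic γ-carbon with the acid chloride, a standard entry to keto-dioxinones, while the second equivalent of dienolate takes up the proton of the more acidic product.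

Step 2
Reactants: 4 6-(3-methoxy-2-oxopropyl)-2,2-dimethyl-4H-1,3-dioxin-4-one; 5 octanoyl chloride
Product: 7 6-(3-methoxy-2,4-dioxoundecyl)-2,2-dimethyl-4H-1,3-dioxin-4-one (racemic), via dilithium dianion of the keto-dioxinone 6 (not isolated)
Conditions: LiN(iPr)2 (2.1 equiv), THF, −78 °C; then 5 (0.5 equiv), −78 to −40 °C; aq. NH4Cl; unreacted 4 recovered
Reagents that add atoms: none
Why: Dianion C-acylation of a keto-dioxinone (the vinylogue of a β-keto ester 1,3-dianion), in which the last-formed and least stabilized enolate carbon, the methoxy-bearing α′ carbon, attacks the acid chloride and the excess dianion serves as the base for the acidic 2-methoxy-1,3-diketone formed.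

Step 3
Reactants: 7 6-(3-methoxy-2,4-dioxoundecyl)-2,2-dimethyl-4H-1,3-dioxin-4-one
Product: 9 5-heptyl-7-hydroxy-6-methoxy-2,2-dimethyl-4H-1,3-benzodioxin-4-one, via aldol carbinol 8 (not isolated)
Conditions: Et3N (5 equiv), CH2Cl2, rt
Reagents that add atoms: none
Why: Et3N removes a proton from the doubly activated C3′ methylene of 7 to give a dienolate running through the dioxinone, whose dioxinone C5 terminus (future C1′) adds to the heptyl ketone carbon (future C6′) to give carbinol 8; E1cB loss of water across C1′–C6′ and enolization of the C4′ ketone through the C5′ hydrogen then deliver arene 9. The closest known reaction type is the amine-mediated aldol aromatization of 6-(2,4-dioxoalkyl)dioxinones to acetonide-masked resorcylates, applied here to a chain that carries an alkoxy group on the central diketone carbon. Ring B closes in a 6-(enolexo)-exo-trig aldol, the only six-membered C–C closure the chain allows, since attack on the nearer ketone would give a four-membered ring. No stereocentre survives, because the methoxy-bearing carbon of 7 and the three sp3 centres of 8 all become arene carbons. The step needs C-cyclization in place of O-cyclization to a pyranone, which should be secured by keeping the dioxinone intact at room temperature (no thermal acylketene) and by the soft vinylogous-ester carbon nucleophile generated under mild amine base. Because the acylal ties up the carboxyl group and the C2′ oxygen, the only free phenol of 9 is the C4′ hydroxyl needed for the ether.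

Step 4
Reactants: 10 4-methoxy-2-methylbenzoic acid; 11 1-bromohexane
Product: 13 2-heptyl-4-methoxybenzoic acid, via dilithiated toluate 12 (not isolated)
Conditions: LiN(iPr)2 (2.2 equiv), THF, −78 to 0 °C; then 11, −78 °C to rt; 1 M HCl
Reagents that add atoms: none
Why: Lateral (benzylic) lithiation of an ortho-toluic acid as its carboxylate dianion followed by SN2 alkylation with a primary bromide, the carboxylate stabilizing the benzylic anion and the amide base being unable to metalate the anisole ring.

Step 5
Reactants: 13 2-heptyl-4-methoxybenzoic acid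
Product: 14 2-heptyl-6-iodo-4-methoxybenzoic acid
Conditions: Pd(OAc)2 (5 mol%), PhI(OAc)2 (0.75 equiv), I2 (0.75 equiv), DMF, 60–80 °C, dark
Reagents that add atoms: iodine, SMILES II (delivered as acetyl hypoiodite, SMILES CC(=O)OI, formed in the flask)
Why: Carboxylate-directed ortho C–H iodination catalysed by divalent palladium (cyclopalladation, oxidation by acetyl hypoiodite, C–I reductive elimination), which has only the single free ortho C–H at C6 to act on, while the coordinating solvent should hold back electrophilic iodination next to the methoxy group.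

Step 6
Reactants: 9 5-heptyl-7-hydroxy-6-methoxy-2,2-dimethyl-4H-1,3-benzodioxin-4-one; 14 2-heptyl-6-iodo-4-methoxybenzoic acid
Product: 15 2-heptyl-6-[(5-heptyl-6-methoxy-2,2-dimethyl-4-oxo-4H-1,3-benzodioxin-7-yl)oxy]-4-methoxybenzoic acid
Conditions: CuI (20 mol%), Cs2CO3 (3 equiv), DMF, 90 °C; then cold dilute HCl
Reagents that add atoms: none
Why: Ullmann-type diaryl ether synthesis accelerated by the ortho carboxylate of the aryl iodide, which delivers monovalent copper to the adjacent C–I bond, with the C4′ hydroxyl as the only phenol of 9 and the C6′ heptyl group shielding the acylal carbonyl from the phenoxide.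

Step 7
Reactants: 15 2-heptyl-6-[(5-heptyl-6-methoxy-2,2-dimethyl-4-oxo-4H-1,3-benzodioxin-7-yl)oxy]-4-methoxybenzoic acid
Product: 16 2-(4-carboxy-3-heptyl-5-hydroxy-2-methoxyphenoxy)-6-heptyl-4-methoxybenzoic acid (CNP0151337.0)
Conditions: KOH, DMSO–H2O, 80 °C; then 1 M HCl, 0 °C
Reagents that add atoms: potassium hydroxide, SMILES [K+].[OH-]
Why: Saponification of the acylal, in which hydroxide attacks the lactone-type carbonyl and the hemiketal collapses with loss of acetone to free the C1′ carboxylate and the C2′ phenoxide, the aryl ethers being inert to base and cold acidification avoiding decarboxylation of the salicylic acid.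

**Compound list**

1 | 2,2,6-trimethyl-4H-1,3-dioxin-4-one | CC1=CC(=O)OC(C)(C)O1 | starting material
2 | methoxyacetyl chloride | COCC(=O)Cl | starting material
3 | lithium 2,2-dimethyl-6-methylidene-6H-1,3-dioxin-4-olate (lithium dienolate of 1) | C=C1C=C(O[Li])OC(C)(C)O1 | intermediate (not isolated)
4 | 6-(3-methoxy-2-oxopropyl)-2,2-dimethyl-4H-1,3-dioxin-4-one | COCC(=O)CC1=CC(=O)OC(C)(C)O1 | intermediate
5 | octanoyl chloride | CCCCCCCC(=O)Cl | starting material
6 | dilithium 1-methoxy-3-(2,2-dimethyl-4-oxido-6H-1,3-dioxin-6-ylidene)prop-1-en-2-olate (dianion of 4) | COC=C(O[Li])C=C1C=C(O[Li])OC(C)(C)O1 | intermediate (not isolated)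
7 | 6-(3-methoxy-2,4-dioxoundecyl)-2,2-dimethyl-4H-1,3-dioxin-4-one, racemic | CCCCCCCC(=O)C(OC)C(=O)CC1=CC(=O)OC(C)(C)O1 | intermediate
8 | 5-heptyl-5-hydroxy-6-methoxy-2,2-dimethyl-4a,5-dihydro-4H-1,3-benzodioxine-4,7(6H)-dione, diastereomer mixture | CCCCCCCC1(O)C(OC)C(=O)C=C2OC(C)(C)OC(=O)C12 | intermediate (not isolated)
9 | 5-heptyl-7-hydroxy-6-methoxy-2,2-dimethyl-4H-1,3-benzodioxin-4-one | CCCCCCCc1c(OC)c(O)cc2OC(C)(C)OC(=O)c12 | intermediate
10 | 4-methoxy-2-methylbenzoic acid | Cc1cc(OC)ccc1C(=O)O | starting material
11 | 1-bromohexane | CCCCCCBr | starting material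
12 | lithium 2-(lithiomethyl)-4-methoxybenzoate | [Li]Cc1cc(OC)ccc1C(=O)O[Li] | intermediate (not isolated)
13 | 2-heptyl-4-methoxybenzoic acid | CCCCCCCc1cc(OC)ccc1C(=O)O | intermediate
14 | 2-heptyl-6-iodo-4-methoxybenzoic acid | CCCCCCCc1cc(OC)cc(I)c1C(=O)O | intermediate
15 | 2-heptyl-6-[(5-heptyl-6-methoxy-2,2-dimethyl-4-oxo-4H-1,3-benzodioxin-7-yl)oxy]-4-methoxybenzoic acid | CCCCCCCc1cc(OC)cc(Oc2cc3OC(C)(C)OC(=O)c3c(CCCCCCC)c2OC)c1C(=O)O | intermediate
16 | 2-(4-carboxy-3-heptyl-5-hydroxy-2-methoxyphenoxy)-6-heptyl-4-methoxybenzoic acid | CCCCCCCc1cc(OC)cc(Oc2cc(O)c(C(=O)O)c(CCCCCCC)c2OC)c1C(=O)O | target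

**Step count and risks**

Total step count: 7. Longest linear sequence: 5 steps (steps 1, 2, 3, 6, 7); the ring A branch (steps 4, 5) joins at step 6.

Steps most likely to fail:

Step 2. The dianion may be acylated on oxygen, or be quenched by proton transfer from the acid chloride (ketene formation), so that little C-acylated diketone forms at the hindered methoxy-bearing carbon. The fallback sets out from 4: its dianion 6 would be added to octanal (THF, −78 °C) in a directed aldol reaction to give 6-(4-hydroxy-3-methoxy-2-oxoundecyl)-2,2-dimethyl-4H-1,3-dioxin-4-one F1 as a diastereomer mixture. Oxidation of the carbinol with Dess–Martin periodinane (CH2Cl2, NaHCO3, 0 °C) would come back to the route at 7. An aldehyde cannot be O-acylated and the aldolate does not consume a second dianion.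

Step 5. Electrophilic iodination of the electron-rich ring next to the methoxy group may compete with the directed palladation, or the catalyst may turn over poorly on the ortho-substituted acid. The fallback sets out from 13:
- esterification (Boc2O, DMAP, t-BuOH) should give tert-butyl 2-heptyl-4-methoxybenzoate F2;
- ester-directed ortho-magnesiation with TMP2Mg·2LiCl (TMP = 2,2,6,6-tetramethylpiperidide; THF, 0 °C to rt) should give [2-(tert-butoxycarbonyl)-3-heptyl-5-methoxyphenyl](2,2,6,6-tetramethylpiperidin-1-yl)magnesium F3;
- quenching with I2 should give tert-butyl 2-heptyl-6-iodo-4-methoxybenzoate F4;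
- cleavage of the tert-butyl ester with CF3CO2H in CH2Cl2 comes back to the route at 14.

The site of iodination is then fixed by a stoichiometric carbanion placed by the ester, and no C–H bond of the ring has to compete for an electrophile.

Step 6. Coupling of the two hindered partners may be slow, so that protodeiodination of 14 and attack of the phenoxide on the acylal of 9 at 90 °C erode the ether formation. The fallback sets out from 14 and 9 and replaces copper catalysis by arylation with a trivalent iodine reagent at low temperature:
- methylation (MeI, K2CO3, DMF) gives methyl 2-heptyl-6-iodo-4-methoxybenzoate F5;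
- oxidation with mCPBA and TsOH·H2O (MeCN, 50 °C) gives methyl 2-heptyl-6-[hydroxy(tosyloxy)-λ3-iodanyl]-4-methoxybenzoate F6;
- F6 is trapped in the same flask by 1,3,5-trimethoxybenzene as [3-heptyl-5-methoxy-2-(methoxycarbonyl)phenyl](2,4,6-trimethoxyphenyl)iodonium 4-methylbenzenesulfonate F7;
- the potassium phenoxide of 9 (K2CO3, MeCN, rt to 50 °C) should take the ortho-substituted aryl group from F7, leaving the trimethoxyphenyl group on iodine, to give methyl 2-heptyl-6-[(5-heptyl-6-methoxy-2,2-dimethyl-4-oxo-4H-1,3-benzodioxin-7-yl)oxy]-4-methoxybenzoate F8;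
- KOH in DMSO–H2O at 90 °C, then cold 1 M HCl, cleaves both the methyl ester and the acylal and comes back to the route at 16.

Further compounds
F1 | step 2 | 6-(4-hydroxy-3-methoxy-2-oxoundecyl)-2,2-dimethyl-4H-1,3-dioxin-4-one, diastereomer mixture | CCCCCCCC(O)C(OC)C(=O)CC1=CC(=O)OC(C)(C)O1
F2 | step 5 | tert-butyl 2-heptyl-4-methoxybenzoate | CCCCCCCc1cc(OC)ccc1C(=O)OC(C)(C)C
F3 | step 5 | [2-(tert-butoxycarbonyl)-3-heptyl-5-methoxyphenyl](2,2,6,6-tetramethylpiperidin-1-yl)magnesium | CCCCCCCc1cc(OC)cc([Mg]N2C(C)(C)CCCC2(C)C)c1C(=O)OC(C)(C)C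
F4 | step 5 | tert-butyl 2-heptyl-6-iodo-4-methoxybenzoate | CCCCCCCc1cc(OC)cc(I)c1C(=O)OC(C)(C)C
F5 | step 6 | methyl 2-heptyl-6-iodo-4-methoxybenzoate | CCCCCCCc1cc(OC)cc(I)c1C(=O)OC
F6 | step 6 | methyl 2-heptyl-6-[hydroxy(tosyloxy)-λ3-iodanyl]-4-methoxybenzoate | CCCCCCCc1cc(OC)cc(I(O)OS(=O)(=O)c2ccc(C)cc2)c1C(=O)OC
F7 | step 6 | [3-heptyl-5-methoxy-2-(methoxycarbonyl)phenyl](2,4,6-trimethoxyphenyl)iodonium 4-methylbenzenesulfonate | CCCCCCCc1cc(OC)cc([I+]c2c(OC)cc(OC)cc2OC)c1C(=O)OC.Cc1ccc(cc1)S(=O)(=O)[O-]
F8 | step 6 | methyl 2-heptyl-6-[(5-heptyl-6-methoxy-2,2-dimethyl-4-oxo-4H-1,3-benzodioxin-7-yl)oxy]-4-methoxybenzoate | CCCCCCCc1cc(OC)cc(Oc2cc3OC(C)(C)OC(=O)c3c(CCCCCCC)c2OC)c1C(=O)OC
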